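The decalin is disconnected across ring B at C5–C10 and C8–C9, so that one intramolecular Diels–Alder reaction of an acyclic (2E,8E,10E)-trienoyl oxazolidinone forms rings A and B together and sets C5, C8, C9 and C10. It exploits the three adjacent ring-B carbons C5 (fusion CH), C10 (methyl-bearing quaternary carbon) and C9 (side-chain CH), and the fact that the C6–OH/C7=C8–C17HO array can be developed from a C6=C7 cycloadduct alkene bearing C17 on C8. The precursor carries the C4 gem-dimethyl tether, a C17 PMB ether and a dienophile whose geometry is fixed by a stereoretentive Suzuki coupling; a chiral Cu(II)–bis(oxazoline) catalyst controls the absolute sense.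

Key step: step 8

Remarks on the chemistry:
- Labdane numbering is used: decalin C1–C10, side chain C11–C12, C13=C14, ester carbon C15, formyloxymethyl carbon C16, formyl carbon C17.
- The target is taken as drawn: C10–CH3 and the C9 side chain lie on one face of the trans-decalin; H5, H9 and the C6 hydroxyl lie on the other.
- C17 is carried as a PMB ether, so that it can be released oxidatively (DDQ) in the presence of the formate and the epoxide.
- "Octalin core of 14" means 5,5,8a-trimethyl-1,2,4a,5,6,7,8,8a-octahydronaphthalene (alkene C6=C7) with C10–CH3, the C9 substituent and the C8 CH2O group on one face and H5, H8, H9 on the other, in the absolute configuration of the SMILES of 14.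

Step 1
Reactants: 1 2,2-dimethylpent-4-enal; 2 triethyl 4-phosphonocrotonate
Product: 3 ethyl (2E,4E)-6,6-dimethylnona-2,4,8-trienoate
Conditions: 2, LiHMDS, THF, −78 °C; then 1, −78 → 0 °C
Reagents that add atoms: none
Why: Vinylogous Horner–Wadsworth–Emmons olefination of a non-enolisable α-quaternary aldehyde, in which the allylic phosphonate anion reacts at the carbon next to phosphorus and the bulky aldehyde substituent should give the (2E,4E)-dienoate (the future C5=C6–C7=C8 diene, C17 as the ester carbon).

Step 2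
Reactants: 3 ethyl (2E,4E)-6,6-dimethylnona-2,4,8-trienoate
Product: 4 (2E,4E)-6,6-dimethylnona-2,4,8-trien-1-ol
Conditions: DIBAL-H (2.2 equiv), CH2Cl2, −78 °C; aq. Rochelle salt
Reagents that add atoms: none
Why: DIBAL-H reduces the dienoate by 1,2-hydride delivery to the dienol and leaves the terminal and conjugated alkenes untouched at low temperature.

Step 3
Reactants: 4 (2E,4E)-6,6-dimethylnona-2,4,8-trien-1-ol
Product: 5 1-({[(2E,4E)-6,6-dimethylnona-2,4,8-trien-1-yl]oxy}methyl)-4-methoxybenzene
Conditions: NaH, THF/DMF, 0 °C; PMBCl, n-Bu4NI (cat.), rt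
Reagents that add atoms: 4-methoxybenzyl chloride, COc1ccc(CCl)cc1
Why: Williamson etherification under basic conditions protects the acid-sensitive dienylic alcohol as the PMB ether that is removed oxidatively near the end.

Step 4
Reactants: 6 methyl acetoacetate
Product: 7 methyl (2E)-3-{[(trifluoromethyl)sulfonyl]oxy}but-2-enoate
Conditions: Tf2O, aq. Me4NOH, hexanes, 5–10 °C
Reagents that add atoms: trifluoromethanesulfonic anhydride, O=S(=O)(OS(=O)(=O)C(F)(F)F)C(F)(F)F
Why: O-Triflation of the β-keto ester enolate under Schotten–Baumann-type conditions with a non-chelating ammonium counter-ion should give the (E)-enol triflate (triflate trans to the ester), which encodes the later dienophile geometry.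

Step 5
Reactants: 5 1-({[(2E,4E)-6,6-dimethylnona-2,4,8-trien-1-yl]oxy}methyl)-4-methoxybenzene; 7 methyl (2E)-3-{[(trifluoromethyl)sulfonyl]oxy}but-2-enoate
Product: 9 methyl (2E,8E,10E)-12-[(4-methoxybenzyl)oxy]-3,7,7-trimethyldodeca-2,8,10-trienoate, via B-alkyl-9-BBN borane 8 (not isolated)
Conditions: 9-BBN (1.1 equiv), THF, 0 °C → rt; then 7, PdCl2(dppf) (5 mol %), 3 M aq. K3PO4, DMF, rt
Reagents that add atoms: none
Why: 9-BBN hydroborates only the terminal alkene (boron on C1), and the B-alkyl Suzuki–Miyaura coupling with the enol triflate is stereoretentive, so C1–C10 forms with the ester cis to the C10 methyl (2E).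

Step 6
Reactants: 9 methyl (2E,8E,10E)-12-[(4-methoxybenzyl)oxy]-3,7,7-trimethyldodeca-2,8,10-trienoate
Product: 10 (2E,8E,10E)-12-[(4-methoxybenzyl)oxy]-3,7,7-trimethyldodeca-2,8,10-trienoic acid
Conditions: LiOH·H2O, THF/MeOH/H2O, 40 °C; then 1 M HCl to pH 4, 0 °C
Reagents that add atoms: lithium hydroxide, [Li+].[OH-]
Why: Saponification of the methyl ester leaves the PMB ether and all three alkene geometries unchanged.

Step 7
Reactants: 10 (2E,8E,10E)-12-[(4-methoxybenzyl)oxy]-3,7,7-trimethyldodeca-2,8,10-trienoic acid; 11 oxazolidin-2-one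
Product: 13 3-{(2E,8E,10E)-12-[(4-methoxybenzyl)oxy]-3,7,7-trimethyldodeca-2,8,10-trienoyl}oxazolidin-2-one, via mixed pivalic anhydride 12 (not isolated)
Conditions: PivCl, Et3N, THF, −20 °C; then LiCl, 11, −20 °C → rt
Reagents that add atoms: none
Why: N-Acylation of the oxazolidinone through the mixed pivalic anhydride with LiCl activation is mild and avoids acid chloride/ketene pathways, so the (2E)-enoyl geometry should be retained.

Step 8
Reactants: 13 3-{(2E,8E,10E)-12-[(4-methoxybenzyl)oxy]-3,7,7-trimethyldodeca-2,8,10-trienoyl}oxazolidin-2-one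
Product: 14 3-{[(1R,2R,4aR,8aR)-2-{[(4-methoxybenzyl)oxy]methyl}-5,5,8a-trimethyl-1,2,4a,5,6,7,8,8a-octahydronaphthalen-1-yl]carbonyl}oxazolidin-2-one
Conditions: [Cu((S,S)-t-Bu-box)](SbF6)2 (10 mol %), CH2Cl2, 25 °C
Reagents that add atoms: none
Why: Proposed new method: two-point chelation of both imide carbonyls to the cationic square-planar Cu(II)–bis(oxazoline) centre lowers the enoyl LUMO and locks it s-cis, and a concerted, asynchronous normal-demand [4+2] of the C5=C6–C7=C8 diene onto C9=C10 forms C8–C9 and C5–C10; the closest known reaction type is the Cu(II)–bis(oxazoline)-catalysed intramolecular Diels–Alder reaction of (E,E,E)-trienoyl oxazolidinones, extended here to a β,β-disubstituted enoyl unit that creates the quaternary C10. Ring B (C5–C6–C7–C8–C9–C10) is the new cyclohexene of the cycloaddition, and ring A (C1–C2–C3–C4–C5–C10) closes as the tether ring through the C5–C10 bond with the four-carbon tether in a chair. C9 and C10 are fixed relative to each other by the (E)-dienophile (acyl and methyl cis) and in the absolute sense by the ligand, whose tert-butyl group is expected to leave the Cα-Re face of C9 open; C5 and C8 follow from the (E,E)-diene (both hydrogens inside) and from the endo position of the chelated carbonyl, which puts the tether exo and so gives the trans ring fusion and the C8 substituent cis to the C9 acyl group. The step needs endo and π-facial selectivity, both resting on the rigid chelate, and enough reactivity at a trisubstituted dienophile, which the SbF6 counter-ion, the intramolecularity and the Thorpe–Ingold effect of the C4 gem-dimethyl group should supply.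

Step 9
Reactants: 14 cycloadduct imide
Product: 15 C9-hydroxymethyl octalin (octalin core of 14 with C11H2OH on C9 and CH2OPMB on C8)
Conditions: LiBH4, MeOH (1 equiv), THF, 0 °C
Reagents that add atoms: none
Why: Reductive cleavage of the N-acyl oxazolidinone by LiBH4 gives the primary C11 alcohol without touching C9 and releases the oxazolidinone.

Step 10
Reactants: 15 C9-hydroxymethyl octalin
Product: 16 C9-formyl octalin (octalin core of 14 with C11HO on C9 and CH2OPMB on C8)
Conditions: DMP, pyridine, CH2Cl2, 0 °C → rt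
Reagents that add atoms: none
Why: Dess–Martin oxidation gives the C11 aldehyde under non-basic conditions, and since C9 already holds its substituent equatorially no epimerisation is expected.

Step 11
Reactants: 16 C9-formyl octalin
Product: 17 C9-vinyl octalin (octalin core of 14 with C11H=C12H2 on C9 and CH2OPMB on C8)
Conditions: Ph3PCH3Br, KHMDS, THF, 0 °C; then 16, 0 °C → rt
Reagents that add atoms: methyltriphenylphosphonium bromide, C[P+](c1ccccc1)(c1ccccc1)c1ccccc1.[Br-]
Why: Wittig methylenation with the small non-stabilised ylide is fast even on hindered α-branched aldehydes and supplies C12 as a terminal alkene for hydroboration.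

Step 12
Reactants: 18 methyl 4-hydroxybut-2-ynoate
Product: 19 methyl (2Z)-4-hydroxy-3-iodobut-2-enoate
Conditions: NaI, AcOH, MeCN, 70 °C
Reagents that add atoms: sodium iodide, [Na+].[I-]
Why: Conjugate hydroiodination of the ynoate proceeds by anti addition of iodide and a proton, giving the (Z)-β-iodo enoate whose hydroxymethyl group is trans to the ester and cannot lactonise.

Step 13
Reactants: 17 C9-vinyl octalin; 19 methyl (2Z)-4-hydroxy-3-iodobut-2-enoate
Product: 21 methyl (2E)-3-(hydroxymethyl)-5-(octalin-9-yl)pent-2-enoate (octalin core of 14 with CH2OPMB on C8; C16–OH free), via B-alkyl-9-BBN borane 20 (not isolated)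
Conditions: 9-BBN (1.5 equiv), THF, 0 °C → rt; then 19, Pd(dppf)Cl2 (10 mol %), AsPh3 (10 mol %), 3 M aq. K3PO4, DMF, rt
Reagents that add atoms: none
Why: 9-BBN selects the terminal vinyl group over the hindered ring alkene (boron on C12), and the B-alkyl Suzuki–Miyaura coupling with the vinyl iodide is stereoretentive, so C12–C13 forms with C12 cis and C16 trans to the ester (13E).

Step 14
Reactants: 21 C16 alcohol
Product: 22 methyl (2E)-3-[(formyloxy)methyl]-5-(octalin-9-yl)pent-2-enoate (octalin core of 14 with CH2OPMB on C8)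
Conditions: acetic formic anhydride, pyridine, CH2Cl2, 0 °C
Reagents that add atoms: acetic formic anhydride, CC(=O)OC=O
Why: Acylation with the mixed anhydride transfers the formyl group to the only free hydroxyl (C16–OH), so no selectivity between hydroxyls is needed.

Step 15
Reactants: 22 C16 formate
Product: 23 6,7-epoxide of 22 (epoxide oxygen on the face opposite the C10 methyl)
Conditions: mCPBA, CH2Cl2, 0 °C
Reagents that add atoms: 3-chloroperbenzoic acid, O=C(OO)c1cccc(Cl)c1
Why: Prilezhaev epoxidation attacks the only electron-rich alkene (C6=C7; the enoate is inert) from the face anti to the axial C10 and C4 methyl groups and the pseudoaxial C8 CH2OPMB group, which sets the C6–O bond anti to the C10 methyl.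

Step 16
Reactants: 23 6,7-epoxide
Product: 24 epoxy alcohol (23 with free C17–OH)
Conditions: DDQ, CH2Cl2/pH 7 phosphate buffer, 0 °C
Reagents that add atoms: none
Why: Oxidative PMB cleavage by DDQ (hydride abstraction, then hydrolysis of the oxocarbenium ion) frees C17–OH under near-neutral conditions that the formate, the epoxide and the enoate tolerate.

Step 17
Reactants: 24 epoxy alcohol
Product: 26 methyl (2E)-5-[(1S,4R,4aR,8aS)-2-formyl-4-hydroxy-5,5,8a-trimethyl-1,4,4a,5,6,7,8,8a-octahydronaphthalen-1-yl]-3-[(formyloxy)methyl]pent-2-enoate (target), via epoxy aldehyde 25 (not isolated)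
Conditions: DMP, pyridine, CH2Cl2, 0 °C → rt; then Et3N, CH2Cl2, 0 °C → rt
Reagents that add atoms: none
Why: Dess–Martin oxidation gives the β,γ-epoxy aldehyde, whose acidic C8–H is removed by the amine so that E1cB opening of the C7–O bond creates the C7=C8 enal while the C6–O bond, and with it the C6 configuration from step 15, stays intact.

Compound list
1 | 2,2-dimethylpent-4-enal | C=CCC(C)(C)C=O | starting material
2 | triethyl 4-phosphonocrotonate | CCOC(=O)/C=C/CP(=O)(OCC)OCC | starting material
3 | ethyl (2E,4E)-6,6-dimethylnona-2,4,8-trienoate | CCOC(=O)/C=C/C=C/C(C)(C)CC=C | intermediate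
4 | (2E,4E)-6,6-dimethylnona-2,4,8-trien-1-ol | OC/C=C/C=C/C(C)(C)CC=C | intermediate
5 | 1-({[(2E,4E)-6,6-dimethylnona-2,4,8-trien-1-yl]oxy}methyl)-4-methoxybenzene | COc1ccc(COC/C=C/C=C/C(C)(C)CC=C)cc1 | intermediate
6 | methyl acetoacetate | COC(=O)CC(C)=O | starting material
7 | methyl (2E)-3-{[(trifluoromethyl)sulfonyl]oxy}but-2-enoate | COC(=O)/C=C(\C)OS(=O)(=O)C(F)(F)F | intermediate
8 | 9-{(5E,7E)-9-[(4-methoxybenzyl)oxy]-4,4-dimethylnona-5,7-dien-1-yl}-9-borabicyclo[3.3.1]nonane | COc1ccc(COC/C=C/C=C/C(C)(C)CCCB2C3CCCC2CCC3)cc1 | intermediate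
9 | methyl (2E,8E,10E)-12-[(4-methoxybenzyl)oxy]-3,7,7-trimethyldodeca-2,8,10-trienoate | COC(=O)/C=C(C)/CCCC(C)(C)/C=C/C=C/COCc1ccc(OC)cc1 | intermediate
10 | (2E,8E,10E)-12-[(4-methoxybenzyl)oxy]-3,7,7-trimethyldodeca-2,8,10-trienoic acid | OC(=O)/C=C(C)/CCCC(C)(C)/C=C/C=C/COCc1ccc(OC)cc1 | intermediate
11 | oxazolidin-2-one | O=C1NCCO1 | starting material
12 | mixed anhydride of acid 10 with pivalic acid | CC(C)(C)C(=O)OC(=O)/C=C(C)/CCCC(C)(C)/C=C/C=C/COCc1ccc(OC)cc1 | intermediate
13 | 3-{(2E,8E,10E)-12-[(4-methoxybenzyl)oxy]-3,7,7-trimethyldodeca-2,8,10-trienoyl}oxazolidin-2-one | O=C1OCCN1C(=O)/C=C(C)/CCCC(C)(C)/C=C/C=C/COCc1ccc(OC)cc1 | intermediate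
14 | 3-{[(1R,2R,4aR,8aR)-2-{[(4-methoxybenzyl)oxy]methyl}-5,5,8a-trimethyl-1,2,4a,5,6,7,8,8a-octahydronaphthalen-1-yl]carbonyl}oxazolidin-2-one | O=C(N1CCOC1=O)[C@@H]1[C@H](COCc2ccc(OC)cc2)C=C[C@@H]2C(C)(C)CCC[C@@]12C | intermediate
15 | C9-hydroxymethyl octalin (core of 14; CH2OPMB on C8) | OC[C@@H]1[C@H](COCc2ccc(OC)cc2)C=C[C@@H]2C(C)(C)CCC[C@@]12C | intermediate
16 | C9-formyl octalin (core of 14; CH2OPMB on C8) | O=C[C@@H]1[C@H](COCc2ccc(OC)cc2)C=C[C@@H]2C(C)(C)CCC[C@@]12C | intermediate
17 | C9-vinyl octalin (core of 14; CH2OPMB on C8) | C=C[C@@H]1[C@H](COCc2ccc(OC)cc2)C=C[C@@H]2C(C)(C)CCC[C@@]12C | intermediate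
18 | methyl 4-hydroxybut-2-ynoate | COC(=O)C#CCO | starting material
19 | methyl (2Z)-4-hydroxy-3-iodobut-2-enoate | COC(=O)/C=C(\I)CO | intermediate
20 | 9-[2-(octalin-9-yl)ethyl]-9-borabicyclo[3.3.1]nonane (core of 14; boron on C12) | C(C[C@@H]1[C@H](COCc2ccc(OC)cc2)C=C[C@@H]2C(C)(C)CCC[C@@]12C)B1C2CCCC1CCC2 | intermediate
21 | methyl (2E)-3-(hydroxymethyl)-5-(octalin-9-yl)pent-2-enoate (core of 14; CH2OPMB on C8) | COC(=O)/C=C(\CC[C@@H]1[C@H](COCc2ccc(OC)cc2)C=C[C@@H]2C(C)(C)CCC[C@@]12C)CO | intermediate
22 | methyl (2E)-3-[(formyloxy)methyl]-5-(octalin-9-yl)pent-2-enoate (core of 14; CH2OPMB on C8) | COC(=O)/C=C(\CC[C@@H]1[C@H](COCc2ccc(OC)cc2)C=C[C@@H]2C(C)(C)CCC[C@@]12C)COC=O | intermediate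
23 | 6,7-epoxide of 22 (oxygen anti to the C10 methyl) | COC(=O)/C=C(\CC[C@@H]1[C@H](COCc2ccc(OC)cc2)[C@H]3O[C@H]3[C@@H]2C(C)(C)CCC[C@@]12C)COC=O | intermediate
24 | epoxy alcohol (23 with C17–OH) | COC(=O)/C=C(\CC[C@@H]1[C@H](CO)[C@H]3O[C@H]3[C@@H]2C(C)(C)CCC[C@@]12C)COC=O | intermediate
25 | β,γ-epoxy aldehyde (24 with C17HO) | COC(=O)/C=C(\CC[C@@H]1[C@H](C=O)[C@H]3O[C@H]3[C@@H]2C(C)(C)CCC[C@@]12C)COC=O | intermediate
26 | methyl (2E)-5-[(1S,4R,4aR,8aS)-2-formyl-4-hydroxy-5,5,8a-trimethyl-1,4,4a,5,6,7,8,8a-octahydronaphthalen-1-yl]-3-[(formyloxy)methyl]pent-2-enoate | COC(=O)/C=C(\CC[C@@H]1C(C=O)=C[C@@H](O)[C@@H]2C(C)(C)CCC[C@@]12C)COC=O | target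

Total step count: 17. Longest linear sequence: 15 steps (1–3, 5–11, 13–17); steps 4 and 12 each prepare a one-step coupling partner.

Steps most likely to fail

Step 8 (the labelled step). The β,β-disubstituted enoyl imide may bind poorly or react slowly at the copper centre, because the C10 methyl sits close to the ligand. The 1,3-diaxial contact that develops between the C4 and C10 methyl groups may also erode the endo (trans-fusion) or the facial preference. The fallback replaces catalyst control by auxiliary control with a stoichiometric, stronger Lewis acid, which is established chemistry for trienoyl oxazolidinones. It sets out from acid 10 and returns at alcohol 15. Acid 10 is converted through the mixed anhydride 12 and lithiated (R)-4-benzyloxazolidin-2-one (THF, −78 °C) into the (R)-4-benzyl trienoyl oxazolidinone F1. Me2AlCl (1.4 equiv, CH2Cl2, −30 °C) forms the cationic aluminium chelate, in which the benzyl group covers the Cα-Si face of C9, and the endo cycloaddition should give the auxiliary-bearing cycloadduct F2. LiBH4 then cleaves the auxiliary and delivers 15.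

Step 13. Hydroboration of the vinyl group next to the congested C9/C10 region may be incomplete, and the alkylborane may undergo protodeboronation or β-hydride loss faster than transmetalation. The fallback builds the chain by substitution at C11 and syn-carbocupration instead. It sets out from alcohol 15 and returns at 21.
- Tf2O/2,6-lutidine gives the C11 triflate F3.
- 3-Lithio-1-(trimethylsilyl)propyne (THF, −78 °C) displaces it to give the trimethylsilyl alkyne F4.
- K2CO3/MeOH gives the terminal alkyne F5.
- n-BuLi then ClCO2Me gives the ynoate F6.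
- The cuprate from (isopropoxydimethylsilyl)methylmagnesium chloride and CuBr·SMe2 (THF, −78 °C) adds syn, placing the new CH2Si group trans to the ester, to give the (E)-β-silylmethyl enoate F7.
- Tamao oxidation (H2O2, KF, KHCO3, THF/MeOH) converts C–Si into the C16 alcohol 21.

Step 16. Once C17–OH is free, the acidic hydroquinone by-product may promote transannular opening of the epoxide by that hydroxyl (attack at C6 from the face opposite the epoxide oxygen), or PMB removal may stall. The fallback changes the order so that no epoxy alcohol is ever present. It sets out from formate 22 and returns at the epoxy aldehyde 25. DDQ on 22 gives the homoallylic C17 alcohol F8. Buffered Dess–Martin oxidation gives the β,γ-unsaturated aldehyde F9. Dimethyldioxirane (acetone, −20 °C) epoxidises C6=C7 from the face anti to the C10 methyl to give 25, which Et3N opens to 26 as in step 17.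

Further compounds
F1 | step 8 | (4R)-4-benzyl-3-{(2E,8E,10E)-12-[(4-methoxybenzyl)oxy]-3,7,7-trimethyldodeca-2,8,10-trienoyl}oxazolidin-2-one | O=C1OC[C@@H](Cc2ccccc2)N1C(=O)/C=C(C)/CCCC(C)(C)/C=C/C=C/COCc1ccc(OC)cc1
F2 | step 8 | (4R)-4-benzyl-3-[(octalin-9-yl)carbonyl]oxazolidin-2-one (core of 14; CH2OPMB on C8) | O=C(N1[C@H](Cc3ccccc3)COC1=O)[C@@H]1[C@H](COCc2ccc(OC)cc2)C=C[C@@H]2C(C)(C)CCC[C@@]12C
F3 | step 13 | C11 trifluoromethanesulfonate of alcohol 15 | FC(F)(F)S(=O)(=O)OC[C@@H]1[C@H](COCc2ccc(OC)cc2)C=C[C@@H]2C(C)(C)CCC[C@@]12C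
F4 | step 13 | 9-[4-(trimethylsilyl)but-3-yn-1-yl] octalin (core of 14; CH2OPMB on C8) | C[Si](C)(C)C#CCC[C@@H]1[C@H](COCc2ccc(OC)cc2)C=C[C@@H]2C(C)(C)CCC[C@@]12C
F5 | step 13 | 9-(but-3-yn-1-yl) octalin (core of 14; CH2OPMB on C8) | C#CCC[C@@H]1[C@H](COCc2ccc(OC)cc2)C=C[C@@H]2C(C)(C)CCC[C@@]12C
F6 | step 13 | methyl 5-(octalin-9-yl)pent-2-ynoate (core of 14; CH2OPMB on C8) | COC(=O)C#CCC[C@@H]1[C@H](COCc2ccc(OC)cc2)C=C[C@@H]2C(C)(C)CCC[C@@]12C
F7 | step 13 | methyl (2E)-3-{[dimethyl(propan-2-yloxy)silyl]methyl}-5-(octalin-9-yl)pent-2-enoate (core of 14; CH2OPMB on C8) | COC(=O)/C=C(\CC[C@@H]1[C@H](COCc2ccc(OC)cc2)C=C[C@@H]2C(C)(C)CCC[C@@]12C)C[Si](C)(C)OC(C)C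
F8 | step 16 | methyl (2E)-3-[(formyloxy)methyl]-5-[8-(hydroxymethyl)octalin-9-yl]pent-2-enoate (core of 14) | COC(=O)/C=C(\CC[C@@H]1[C@H](CO)C=C[C@@H]2C(C)(C)CCC[C@@]12C)COC=O
F9 | step 16 | methyl (2E)-3-[(formyloxy)methyl]-5-(8-formyloctalin-9-yl)pent-2-enoate (core of 14) | COC(=O)/C=C(\CC[C@@H]1[C@H](C=O)C=C[C@@H]2C(C)(C)CCC[C@@]12C)COC=O
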